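The number to argue over is 0.501, the natural logarithm of substrate charged over substrate left in the larch run at 40.0 h; call it the reach of a dose of enzyme.

| flask | substrate | enzyme | remark | time |
|---|---|---|---|---|
| larch | 10 mM | 1 µM | the very flask that is asked about, followed so far |  |
| cedar | 15 mM | 1 µM | run made earlier |  |
| flask | 10 mM | 1.0 µM |  | 2.5 d |

| run | time / h | product / % | substrate / % |
|---|---|---|---|
| larch | 10.0 | 27.6 | 73.8 |
| larch | 20.0 | 33.1 | 67.2 |
| larch | 25.0 | 34.5 | 63.3 |
| larch | 40.0 | 38.6 | 60.6 |
| cedar | 0.333 | 2.8 | 98.7 |
| cedar | 0.833 | 4.3 | 95.6 |
| cedar | 2.00 | 9.9 | 90.6 |
| cedar | 4.00 | 14.1 | 84.1 |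

(standard deviation of a reading: 1 percentage point)

- removed product is counted in
- the numbers in the tables scatter with a standard deviation of 1 percentage point
- additions bring no volume worth counting

- south: at 2.5 d take out 90% of the product then present, then wait 20 h
- north-east: at 2.5 d add substrate, 50.0% of the amount charged, then wait 20 h
- south-west: at 2.5 d add enzyme, 50.0% of the amount charged, then wait 20 h
- south-east: change nothing and wait 20 h more

* product, in percent of the substrate first charged, at 2.5 d
* the remedy with the largest gain of product, or "none" below 2 percentage points (south / north-east / south-west / south-east / none)
* product present, with what was taken out counted in, in percent of the substrate first charged, after south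
* product present, with what was taken out counted in, in percent of the substrate first charged, after south-west

Larch is the flask asked about, and Ada and Ben disagree on why it slows. Ben reads an equilibrium. Product over substrate stands at 0.637 in the last larch reading, and he takes that as the final ratio. Taking out 90% of the product should then restart the flask. If it returns to that ratio, south gives 59.8%, with the removed product counted in.

Ada reads enzyme death (deactivation). Suppose the rate of ln c_substrate is proportional to live enzyme, and live enzyme decays exponentially. The area under a falling exponential is its height times its decay time. So ln c_substrate can fall by a fixed total, the reach, and that total is proportional to the dose.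

Her numbers come from two runs. Cedar's early rate constant reads 0.0433 h⁻¹, while larch between its last two readings gives 0.00291 h⁻¹, far less. Reach over early rate constant gives an enzyme lifetime of 11.6 h, shorter than the wait of 20 h.

I side with Ada and reckon product near 39.4% now. Enzyme added at 50.0% of the charge carries a reach of 0.250. Spent whole on the substrate of the last reading, it gives 52.8% as my ceiling, above the forecast's value.

The forecast, on Ada's side, says “Enzyme death fits better”. It gives 40.5% now (range 39% to 42.5%), south-west as best, 41% after south and 51% after south-west.

The flask gives 40.8%, and south-west gains most, 8.6 percentage points, while south gives 44.8%, not Ben's 59.8%.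

    2 complex → spent catalyst (k = 20000 L mol⁻¹ min⁻¹)
    complex ⇌ enzyme + product (K = 0.00600 M, k = 36.0 min⁻¹)
    substrate + enzyme ⇌ complex (K = 190 L mol⁻¹, k = 1.50 × 10⁵ L mol⁻¹ min⁻¹)

At 60.0 h spent catalyst holds 97.8% of the catalyst charged. The added enzyme went with a fall of ln c_substrate by 0.158 in 20 h, less than the 0.250 reckoned. With 2.5 mM of substrate, the same flask at 60.0 h shows a fall of 0.761, more than the reach read in larch at 40.0 h. In that flask Ben's reading fits: product over substrate is 1.14, beside 1.14 from the two equilibrium constants multiplied, with enzyme still at 13.4%.

The earlier runs and the new flask are simulated with constants of no real substance, and the scatter is random.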